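**Retrosynthetic overview**
- Last disconnection: the two C–Br bonds on the hydroxylated ring (ortho and para to the free OH), made by electrophilic bromination of a 2-aryloxyphenol.
- Key disconnection: the diaryl ether C–O bond. The phenol oxygen and the arene carbon are both normally nucleophilic, so the 2,4-dibromophenyl carbon is used with reversed polarity, as an aryl cation equivalent (aryl-λ3-iodane), and joined to unprotected catechol.
- The iodonium salt comes from 2,4-dibromo-1-iodobenzene and 1,3,5-trimethoxybenzene (non-transferred dummy aryl) in a one-pot oxidation/arylation.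
- No ring is built: both benzene rings are bought intact, and there is no stereocentre to set.

Assumption: the target is achiral (no stereocentre, freely rotating diaryl ether), so "single enantiomer" simply means the compound as drawn.

**Step 1**
Reactants: 1 2,4-dibromo-1-iodobenzene; 2 1,3,5-trimethoxybenzene
Product: 4 (2,4-dibromophenyl)(2,4,6-trimethoxyphenyl)iodonium tosylate, via Koser-type iodane 3 (not isolated)
Conditions: mCPBA (1.1 equiv), TsOH·H2O (1.05 equiv), MeCN, 77 °C, 45 min; then 2 (1.05 equiv), 77 °C, 10 min; precipitate with Et2O
Reagents that add atoms: p-toluenesulfonic acid (used as monohydrate), Cc1ccc(cc1)S(=O)(=O)O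
Why: One-pot Koser-type oxidation of the aryl iodide to ArI(OH)OTs followed by electrophilic aromatic substitution on the very electron-rich trimethoxybenzene gives the unsymmetrical diaryliodonium tosylate; the aryl bromides are inert to peracid and no stereocentre is formed.

**Step 2**
Reactants: 4 (2,4-dibromophenyl)(2,4,6-trimethoxyphenyl)iodonium tosylate; 5 catechol (benzene-1,2-diol, 3 equiv)
Product: 7 2-(2,4-dibromophenoxy)phenol, via aryloxy-λ3-iodane 6 (not isolated)
Conditions: K2CO3 (1.2 equiv), degassed MeCN, Ar, 60 °C; aqueous wash removes excess catechol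
Reagents that add atoms: none
Why: Metal-free O-arylation by ligand coupling of a diaryl-λ3-iodane (aryl cation equivalent): the catechol mono-phenoxide exchanges onto iodine(III) and couples with the electron-poorer, ortho-substituted 2,4-dibromophenyl group while the trimethoxyphenyl group leaves as the aryl iodide; excess catechol and one equivalent of mild base hold the reaction at mono-arylation, and no stereocentre is formed.

**Step 3**
Reactants: 7 2-(2,4-dibromophenoxy)phenol
Product: 9 2,4-dibromo-6-(2,4-dibromophenoxy)phenol, via para-monobromide 8 (not isolated)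
Conditions: Br2 (2.05 equiv), AcOH, 15 °C to rt; aq. Na2S2O3 quench
Reagents that add atoms: bromine, BrBr
Why: Electrophilic aromatic bromination directed by the free OH, which is a much stronger activator than the electron-poor aryloxy group, goes first para and then ortho to OH; the already dibrominated phenoxy ring is too deactivated to react with two equivalents, and no stereocentre is formed.

**Compound list**
1 | 2,4-dibromo-1-iodobenzene | Brc1ccc(I)c(Br)c1 | starting material
2 | 1,3,5-trimethoxybenzene | COc1cc(OC)cc(OC)c1 | starting material
3 | 2,4-dibromo-1-[hydroxy(tosyloxy)-λ3-iodanyl]benzene | OI(OS(=O)(=O)c1ccc(C)cc1)c1ccc(Br)cc1Br | intermediate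
4 | (2,4-dibromophenyl)(2,4,6-trimethoxyphenyl)iodonium 4-methylbenzenesulfonate | COc1cc(OC)c([I+]c2ccc(Br)cc2Br)c(OC)c1.Cc1ccc(cc1)S(=O)(=O)[O-] | intermediate
5 | catechol (benzene-1,2-diol) | Oc1ccccc1O | starting material
6 | (2,4-dibromophenyl)(2-hydroxyphenoxy)(2,4,6-trimethoxyphenyl)-λ3-iodane | Oc1ccccc1OI(c1ccc(Br)cc1Br)c1c(OC)cc(OC)cc1OC | intermediate
7 | 2-(2,4-dibromophenoxy)phenol | Oc1ccccc1Oc1ccc(Br)cc1Br | intermediate
8 | 4-bromo-2-(2,4-dibromophenoxy)phenol | Oc1ccc(Br)cc1Oc1ccc(Br)cc1Br | intermediate
9 | 2,4-dibromo-6-(2,4-dibromophenoxy)phenol | Oc1c(Br)cc(Br)cc1Oc1ccc(Br)cc1Br | target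

**Total step count:** 3
**Longest linear sequence:** 3 (1 → 4 → 7 → 9)

**Steps most likely to fail, with fallbacks**

Step 2 (highest risk). Free catechol may be arylated twice to the 1,2-bis(aryloxy)benzene or be oxidised by the iodine(III) salt. The fallback sets out from 4 and returns at 7. Iodonium salt 4 is coupled under the same mild base conditions with purchased guaiacol (2-methoxyphenol), which has only one nucleophilic oxygen and cannot form an o-quinone. This gives 2,4-dibromo-1-(2-methoxyphenoxy)benzene F1. The methyl ether is then cleaved with BBr3 in CH2Cl2 (−78 to 0 °C), which leaves the diaryl ether and the aryl bromides untouched, to give 7.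

Step 3. Some bromination para to the aryloxy group, or over-bromination, would give inseparable isomers. The fallback sets out from 4 and returns at 9, with both ring bromines already in place before the ether bond is made. Purchased 3,5-dibromosalicylaldehyde is O-methylated (MeI, K2CO3, DMF) to 3,5-dibromo-2-methoxybenzaldehyde F2. Baeyer–Villiger oxidation (mCPBA, CH2Cl2, reflux) gives 3,5-dibromo-2-methoxyphenyl formate F3. Cleavage with KOH in MeOH/H2O and acidification gives 3,5-dibromo-2-methoxyphenol F4. This phenol is O-arylated with iodonium salt 4 (K2CO3, MeCN, 60 °C) to 1,5-dibromo-3-(2,4-dibromophenoxy)-2-methoxybenzene F5. BBr3 demethylation then gives 9 with unambiguous regiochemistry.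

Step 1. The electron-poor Koser-type intermediate may oxidise trimethoxybenzene instead of arylating it. The fallback sets out from 1 and returns at 7. Aryl iodide 1 is oxidised with mCPBA in the presence of TfOH (CH2Cl2, rt to 40 °C) and purchased 1,3-dibromobenzene. The arene is attacked at C4 (ortho/para to its bromines), giving symmetric bis(2,4-dibromophenyl)iodonium trifluoromethanesulfonate F6. With two identical aryl groups there is no question of which one transfers. F6 is used in place of 4 with catechol 5 (K2CO3, MeCN, 60 °C) to give 7, and the aryl iodide 1 that is released can be recycled.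

**Further compounds**
F1 | step 2 | 2,4-dibromo-1-(2-methoxyphenoxy)benzene | COc1ccccc1Oc1ccc(Br)cc1Br
F2 | step 3 | 3,5-dibromo-2-methoxybenzaldehyde | COc1c(Br)cc(Br)cc1C=O
F3 | step 3 | 3,5-dibromo-2-methoxyphenyl formate | COc1c(Br)cc(Br)cc1OC=O
F4 | step 3 | 3,5-dibromo-2-methoxyphenol | COc1c(Br)cc(Br)cc1O
F5 | step 3 | 1,5-dibromo-3-(2,4-dibromophenoxy)-2-methoxybenzene | COc1c(Br)cc(Br)cc1Oc1ccc(Br)cc1Br
F6 | step 1 | bis(2,4-dibromophenyl)iodonium trifluoromethanesulfonate | Brc1ccc([I+]c2ccc(Br)cc2Br)c(Br)c1.[O-]S(=O)(=O)C(F)(F)F
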